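Ring B of the spiro[5.5]undecane is built in one operation on a preformed ring A: an enantioselective Lewis-acid-catalysed formal [4+2] spiroannulation joins the exocyclic enone of (E)-6-ethylidene-3-methylcyclohex-2-enone to the silyl dienol ether of mesityl oxide, forming C7–C8 and C6–C11 (numbering: C1 carbinol, C3 CMeCl, C4 CHBr, C6 spiro, C7 CMe–O, C10 CBr–O, C11 CMe2). The step exploits the vicinal quaternary pair C6/C11 of ring B, flanked by the C1 carbinol of ring A (latent dienophile carbonyl) and the oxygenated C7–C10 array (latent 2-silyloxydiene), and sets the spiro centre. From it, C1 reduction, ring A bromochlorination and both ring B epoxides are relayed.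

Key step: step 3

Remark on numbering: all spirocycles carry one fixed spiro[5.5]undecane numbering (ring A = C1–C5, C6 = spiro atom, ring B = C7–C11), kept for comparison and not adjusted to lowest locants.
Assumption: the sense of induction of the oxazaborolidine in step 3 cannot be predicted with confidence for this enone class; the (S)-catalyst is written, and the antipode that delivers (6R)-8 is to be used.
Remark: 13 and 14 are carried as stereoisomer mixtures at C10 (and C9), because both carbons become sp2 in step 9.

Step 1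
Reactants: 1 mesityl oxide (4-methylpent-3-en-2-one)
Product: 2 2-(tert-butyldimethylsilyloxy)-4-methylpenta-1,3-diene
Conditions: LiN(iPr)2, THF, −78 °C; tBuMe2SiCl, DMPU, −78 → 0 °C
Reagents that add atoms: tert-butyldimethylsilyl chloride, CC(C)(C)[Si](C)(C)Cl
Why: Kinetic deprotonation of the enone at the α'-methyl group and O-silylation should give the cross-conjugated 2-silyloxydiene (silyl enol ether formation).

Step 2
Reactants: 3 3-methylcyclohex-2-en-1-one; 4 acetaldehyde
Product: 6 (E)-6-ethylidene-3-methylcyclohex-2-en-1-one, via aldol mesylate 5 (not isolated)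
Conditions: LiN(iPr)2, THF, −78 °C; CH3CHO; MsCl, −78 → 0 °C; DBU, rt
Reagents that add atoms: none
Why: The kinetic α'-enolate should add to acetaldehyde, and mesylation followed by E1cB elimination should give the more stable E-ethylidene dienone (aldol condensation).

Step 3
Reactants: 6 (E)-6-ethylidene-3-methylcyclohex-2-en-1-one; 2 2-(tert-butyldimethylsilyloxy)-4-methylpenta-1,3-diene
Product: 8 (6R,7S)-3,7,11,11-tetramethylspiro[5.5]undec-2-ene-1,9-dione, via silyl enol ether 7 (not isolated)
Conditions: (S)-3,3-diphenyl-1-(o-tolyl)tetrahydro-1H,3H-pyrrolo[1,2-c][1,3,2]oxazaborole (20 mol %), AlBr3 (16 mol %), CH2Cl2, −78 → −40 °C; then 1 M HCl, THF, 0 °C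
Reagents that add atoms: none
Why: Proposed new method: the AlBr3-activated oxazaborolidine binds the ring A carbonyl of 6, the unsubstituted CH2 terminus of 2 adds to the ethylidene β-carbon (Mukaiyama–Michael, C7–C8) and the boron dienolate so formed closes through its α-carbon onto the gem-dimethyl terminus of the silyloxyallyl cation (C6–C11), an asynchronous formal [4+2] cycloaddition whose closest known types are the AlBr3/AlMe3- and HNTf2-promoted racemic Diels–Alder reactions of 4,4-disubstituted 2-silyloxydienes with hindered enones (vicinal quaternary carbons) and the oxazaborolidinium-catalysed enantioselective Diels–Alder reactions of 2-silyloxydienes with enones. Ring B closes as a six-membered carbocycle, in the stepwise limit by a 6-(enolexo)-endo-trig Michael closure. The spiro centre C6 is controlled by the catalyst, which shields one face of the s-cis-locked exocyclic enone, while C7 follows from the E geometry of the ethylidene group and is erased in step 4. The step needs site selectivity for the exocyclic over the ring enone, secured by the unhindered β-CH(Me) terminus against the β,β-disubstituted ring position, and regioselectivity, secured by the polarity of the 2-silyloxydiene. Acidic work-up should hydrolyse the silyl enol ether to the C9 ketone.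

Step 4
Reactants: 8 (6R,7S)-3,7,11,11-tetramethylspiro[5.5]undec-2-ene-1,9-dione
Product: 9 (S)-3,7,11,11-tetramethylspiro[5.5]undeca-2,7-diene-1,9-dione
Conditions: Pd(OCOCF3)2 (5 mol %), DMSO (10 mol %), O2 (1 atm), AcOH, 80 °C
Reagents that add atoms: none
Why: The palladium enolate of the C9 ketone can undergo β-hydride elimination only toward C7–H because C11 is quaternary, so a single ring B enone should form (aerobic palladium-catalysed α,β-dehydrogenation of a ketone).

Step 5
Reactants: 9 (S)-3,7,11,11-tetramethylspiro[5.5]undeca-2,7-diene-1,9-dione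
Product: 10 (R)-3,7,11,11-tetramethyl-9-(triisopropylsilyloxy)spiro[5.5]undeca-2,7,9-trien-1-one
Conditions: LiN(SiMe3)2, THF, −78 °C; iPr3SiOTf, −78 → 0 °C
Reagents that add atoms: triisopropylsilyl triflate, CC(C)[Si](OS(=O)(=O)C(F)(F)F)(C(C)C)C(C)C
Why: Kinetic deprotonation should occur at C10, the only α'-CH2 in the molecule (the ring A enone has a quaternary α' carbon), and O-silylation masks the C9 ketone while storing a nucleophilic C10 (silyl dienol ether formation).

Step 6
Reactants: 10 (R)-3,7,11,11-tetramethyl-9-(triisopropylsilyloxy)spiro[5.5]undeca-2,7,9-trien-1-one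
Product: 12 (1S,6R)-3,7,11,11-tetramethyl-9-(triisopropylsilyloxy)spiro[5.5]undeca-3,7,9-trien-1-ol, via deconjugated ketone 11 (not isolated)
Conditions: KOtBu, tBuOH–THF, 0 °C; inverse quench into AcOH/THF, −78 °C; crude 11, (R)-1-methyl-3,3-diphenyltetrahydro-1H,3H-pyrrolo[1,2-c][1,3,2]oxazaborole (20 mol %), catecholborane, PhMe, −78 °C
Reagents that add atoms: none
Why: Equilibrating γ-deprotonation should give the endocyclic dienolate and kinetic α-protonation deconjugates the enone (classical base-mediated deconjugation of a β-methyl enone), after which the CBS reduction, which distinguishes the quaternary C6 from the C2 methylene, should deliver hydride under reagent control to set (1S).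

Step 7
Reactants: 12 (1S,6R)-3,7,11,11-tetramethyl-9-(triisopropylsilyloxy)spiro[5.5]undeca-3,7,9-trien-1-ol
Product: 13 (1S,3S,4S,6R)-4,10-dibromo-3-chloro-1-hydroxy-3,7,11,11-tetramethylspiro[5.5]undec-7-en-9-one (C10 epimer mixture)
Conditions: Bu4N+ BrCl2− (2.2 equiv), CH2Cl2, −78 → −20 °C
Reagents that add atoms: tetrabutylammonium dichlorobromate (Bu4N+ BrCl2−, written as Bu4N+ Cl− with BrCl), CCCC[N+](CCCC)(CCCC)CCCC.[Cl-].ClBr
Why: One equivalent should brominate the silyl dienol ether at C10 (electrophilic bromination of a silyl enol ether) and the second should add across the ring A alkene through a bromonium ion formed on the face of the C1 hydroxyl, anti to the pseudo-axial C7 branch, which chloride opens at the tertiary carbon from the other face (Markovnikov anti-bromochlorination).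

Step 8
Reactants: 13 (1S,3S,4S,6R)-4,10-dibromo-3-chloro-1-hydroxy-3,7,11,11-tetramethylspiro[5.5]undec-7-en-9-one
Product: 14 (1S,3S,4S,6R)-4,10-dibromo-3-chloro-3,7,11,11-tetramethylspiro[5.5]undec-7-ene-1,9-diol (C9/C10 stereoisomer mixture)
Conditions: NaBH4, CeCl3·7H2O, MeOH, −78 °C
Reagents that add atoms: none
Why: The Luche reduction should give clean 1,2-reduction of the α'-bromo enone, and the configuration of the new carbinol is irrelevant because C9 becomes sp2 in step 9.

Step 9
Reactants: 14 (1S,3S,4S,6R)-4,10-dibromo-3-chloro-3,7,11,11-tetramethylspiro[5.5]undec-7-ene-1,9-diol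
Product: 15 (1S,3S,4S,6R)-4,10-dibromo-3-chloro-3,7,11,11-tetramethylspiro[5.5]undeca-7,9-dien-1-ol
Conditions: Ph2S[OC(CF3)2Ph]2 (1.1 equiv), CH2Cl2, −20 → 0 °C
Reagents that add atoms: none
Why: The sulfurane should activate the allylic C9 hydroxyl much faster than the hindered neopentyl-type C1 hydroxyl, and the only β-hydrogen sits on C10, so elimination should give the 10-bromo-7,9-diene (sulfurane-mediated dehydration).

Step 10
Reactants: 15 (1S,3S,4S,6R)-4,10-dibromo-3-chloro-3,7,11,11-tetramethylspiro[5.5]undeca-7,9-dien-1-ol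
Product: 16 prepacifenol, (1S,3S,4S,6R,7S,8R)-4,10-dibromo-3-chloro-7,8-epoxy-3,7,11,11-tetramethylspiro[5.5]undec-9-en-1-ol
Conditions: VO(acac)2 (5 mol %), tBuOOH (decane), PhMe, 0 °C → rt; chromatography on Et3N-deactivated silica
Reagents that add atoms: tert-butyl hydroperoxide, CC(C)(C)OO
Why: The vanadate ester of the homoallylic C1 hydroxyl should deliver oxygen to the electron-richer trisubstituted C7=C8 alkene on the face of ring B that carries C1, leaving the vinyl bromide untouched (hydroxyl-directed vanadium-catalysed epoxidation).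

Step 11
Reactants: 16 prepacifenol
Product: 17 prepacifenol epoxide, (1S,3S,4S,6R,7S,8R,9R,10R)-4,10-dibromo-3-chloro-7,8:9,10-diepoxy-3,7,11,11-tetramethylspiro[5.5]undecan-1-ol
Conditions: dimethyldioxirane, acetone–CH2Cl2, 0 °C → rt
Reagents that add atoms: dimethyldioxirane, CC1(C)OO1
Why: The neutral dioxirane should epoxidise the remaining vinyl bromide from the face opposite the existing epoxide, as is usual for cyclohexadiene monoepoxides, to give the trans-diepoxide without acid-induced ether formation (dioxirane epoxidation).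

Compound list
1 | mesityl oxide (4-methylpent-3-en-2-one) | CC(=O)C=C(C)C | starting material
2 | 2-(tert-butyldimethylsilyloxy)-4-methylpenta-1,3-diene | C=C(O[Si](C)(C)C(C)(C)C)C=C(C)C | intermediate
3 | 3-methylcyclohex-2-en-1-one | CC1=CC(=O)CCC1 | starting material
4 | acetaldehyde | CC=O | starting material
5 | 6-[1-(methylsulfonyloxy)ethyl]-3-methylcyclohex-2-en-1-one (racemic diastereomer mixture) | CC1=CC(=O)C(CC1)C(C)OS(C)(=O)=O | intermediate
6 | (E)-6-ethylidene-3-methylcyclohex-2-en-1-one | C/C=C1\CCC(C)=CC1=O | intermediate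
7 | (6R,7S)-9-(tert-butyldimethylsilyloxy)-3,7,11,11-tetramethylspiro[5.5]undeca-2,9-dien-1-one | CC1(C)[C@@]2(CCC(C)=CC2=O)[C@@H](C)CC(O[Si](C)(C)C(C)(C)C)=C1 | intermediate
8 | (6R,7S)-3,7,11,11-tetramethylspiro[5.5]undec-2-ene-1,9-dione | CC1(C)[C@@]2(CCC(C)=CC2=O)[C@@H](C)CC(=O)C1 | intermediate
9 | (S)-3,7,11,11-tetramethylspiro[5.5]undeca-2,7-diene-1,9-dione | CC1(C)[C@@]2(CCC(C)=CC2=O)C(C)=CC(=O)C1 | intermediate
10 | (R)-3,7,11,11-tetramethyl-9-(triisopropylsilyloxy)spiro[5.5]undeca-2,7,9-trien-1-one | CC1(C)[C@@]2(CCC(C)=CC2=O)C(C)=CC(O[Si](C(C)C)(C(C)C)C(C)C)=C1 | intermediate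
11 | (R)-3,7,11,11-tetramethyl-9-(triisopropylsilyloxy)spiro[5.5]undeca-3,7,9-trien-1-one | CC1(C)[C@@]2(CC=C(C)CC2=O)C(C)=CC(O[Si](C(C)C)(C(C)C)C(C)C)=C1 | intermediate
12 | (1S,6R)-3,7,11,11-tetramethyl-9-(triisopropylsilyloxy)spiro[5.5]undeca-3,7,9-trien-1-ol | CC1(C)[C@@]2(CC=C(C)C[C@@H]2O)C(C)=CC(O[Si](C(C)C)(C(C)C)C(C)C)=C1 | intermediate
13 | (1S,3S,4S,6R)-4,10-dibromo-3-chloro-1-hydroxy-3,7,11,11-tetramethylspiro[5.5]undec-7-en-9-one (C10 epimers, bromine trans to chlorine in ring A) | CC1(C)[C@@]2(C[C@H](Br)[C@@](C)(Cl)C[C@@H]2O)C(C)=CC(=O)C1Br | intermediate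
14 | (1S,3S,4S,6R)-4,10-dibromo-3-chloro-3,7,11,11-tetramethylspiro[5.5]undec-7-ene-1,9-diol (C9/C10 stereoisomers) | CC1(C)[C@@]2(C[C@H](Br)[C@@](C)(Cl)C[C@@H]2O)C(C)=CC(O)C1Br | intermediate
15 | (1S,3S,4S,6R)-4,10-dibromo-3-chloro-3,7,11,11-tetramethylspiro[5.5]undeca-7,9-dien-1-ol | CC1(C)[C@@]2(C[C@H](Br)[C@@](C)(Cl)C[C@@H]2O)C(C)=CC=C1Br | intermediate
16 | prepacifenol, (1S,3S,4S,6R,7S,8R)-4,10-dibromo-3-chloro-7,8-epoxy-3,7,11,11-tetramethylspiro[5.5]undec-9-en-1-ol (epoxide oxygen on the ring B face that carries C1) | CC1(C)[C@@]2(C[C@H](Br)[C@@](C)(Cl)C[C@@H]2O)[C@]2(C)O[C@@H]2C=C1Br | intermediate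
17 | prepacifenol epoxide, (1S,3S,4S,6R,7S,8R,9R,10R)-4,10-dibromo-3-chloro-7,8:9,10-diepoxy-3,7,11,11-tetramethylspiro[5.5]undecan-1-ol (trans-diepoxide) | CC1(C)[C@@]2(C[C@H](Br)[C@@](C)(Cl)C[C@@H]2O)[C@]2(C)O[C@@H]2[C@H]2O[C@]21Br | target

Total step count: 11
Longest linear sequence: 10 steps (steps 2–11, from 3-methylcyclohex-2-en-1-one); the diene 2 joins in step 3 after one step.

Steps most likely to fail

Step 3. The chiral Lewis acid may discriminate poorly between the enone faces, or achiral silyl-cation catalysis may outrun it, so that the spiro centre forms with low enantiomeric purity; the closure to the vicinal quaternary pair may also stall at the Michael adduct. Fallback: the annulation is run from 6 and 2 with the achiral mixed Lewis acid AlBr3/AlMe3 (CH2Cl2–PhMe, −5 °C), a known racemic reaction type for such hindered diene/enone pairs. This gives 7 together with its mirror image, the (6S,7R)-silyl enol ether F1, and after the same acidic work-up 8 together with the (6S,7R)-diketone F2. The two diketones are separated by preparative chromatography on a chiral stationary phase (supercritical CO2/MeOH), and the route is rejoined at 8.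

Step 7. The bromonium ion may form on the other face of the ring A alkene (poor facial selectivity, giving the 3,4-bis-epimer), or the C1 hydroxyl may capture it. Fallback, which turns that facial preference to advantage, sets out from 12. NBS (1 equiv, THF, −78 °C) converts only the silyl dienol ether into the 10-bromo enone with the ring A alkene intact, bromo enone F3. Dimethyldioxirane then epoxidises the ring A alkene on the face anti to the hydroxyl to give the epoxide F4. Li2NiBr4 (THF) opens it at the secondary carbon C4 with inversion to give the trans-bromohydrin F5. HCl in CH2Cl2 finally replaces the tertiary hydroxyl by chloride with retention, through the bromonium ion now formed on a defined face, and the route is rejoined at 13.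

Step 6. The substrate may override the catalyst in the reduction of the hindered C1 ketone (poor facial selectivity), and the deconjugated ketone may slip back into conjugation during a slow reduction. Fallback sets out from 11. The crude deconjugated ketone is bromochlorinated at once (Bu4N+ BrCl2−, 2.2 equiv, CH2Cl2, −78 °C), which removes the alkene that allows reconjugation and gives the bromochloro dione F6. NaBH4/CeCl3·7H2O (MeOH, −78 °C) then reduces both ketones, the now syn-axial C3 methyl blocking the axial trajectory at C1 so that hydride arrives equatorially under substrate control. This gives 14, where the route is rejoined.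

Further compounds
F1 | step 3 | (6S,7R)-9-(tert-butyldimethylsilyloxy)-3,7,11,11-tetramethylspiro[5.5]undeca-2,9-dien-1-one (enantiomer of 7) | CC1(C)[C@]2(CCC(C)=CC2=O)[C@H](C)CC(O[Si](C)(C)C(C)(C)C)=C1
F2 | step 3 | (6S,7R)-3,7,11,11-tetramethylspiro[5.5]undec-2-ene-1,9-dione (enantiomer of 8) | CC1(C)[C@]2(CCC(C)=CC2=O)[C@H](C)CC(=O)C1
F3 | step 7 | (1S,6R)-10-bromo-1-hydroxy-3,7,11,11-tetramethylspiro[5.5]undeca-3,7-dien-9-one (C10 epimers) | CC1(C)[C@@]2(CC=C(C)C[C@@H]2O)C(C)=CC(=O)C1Br
F4 | step 7 | (1S,3S,4R,6R)-10-bromo-3,4-epoxy-1-hydroxy-3,7,11,11-tetramethylspiro[5.5]undec-7-en-9-one (epoxide anti to the hydroxyl, C10 epimers) | CC1(C)[C@@]2(C[C@H]3O[C@@]3(C)C[C@@H]2O)C(C)=CC(=O)C1Br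
F5 | step 7 | (1S,3S,4S,6R)-4,10-dibromo-1,3-dihydroxy-3,7,11,11-tetramethylspiro[5.5]undec-7-en-9-one (C10 epimers) | CC1(C)[C@@]2(C[C@H](Br)[C@@](C)(O)C[C@@H]2O)C(C)=CC(=O)C1Br
F6 | step 6 | (3S,4S,6R)-4,10-dibromo-3-chloro-3,7,11,11-tetramethylspiro[5.5]undec-7-ene-1,9-dione (C10 epimers) | CC1(C)[C@@]2(C[C@H](Br)[C@@](C)(Cl)CC2=O)C(C)=CC(=O)C1Br
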